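**Remarks.** Racemic compounds 5–9 are written with the SMILES of the enantiomer that belongs to the target series. The β-keto esters 16 and 17 are written as their enols. The sense of induction of the copper catalyst in step 8 is assumed to follow that known for glyoxylate esters; if it proves opposite, the antipodal ligand is used.

## The problem

Target 18 has three rings. Ring A is a δ-lactone, spiro-joined to ring B, a cyclopentanone, which is cis-fused to ring C, a γ-lactone with a gem-dimethyl carbon. The spiro carbon is quaternary and sits between the ring B ketone and the ring A lactone carbonyl. Beside it lie three contiguous crowded carbons: the ring-fusion C(CH3), the ring-fusion CH and the C(CH3)2–O carbon.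

There are five stereocentres. The two ring-fusion centres fix each other through the cis fusion, and the folded B/C bicycle can direct the spiro centre through its convex face. The two centres of ring A (the CH with the isopropenyl group and the O–CH with the isobutyryl group, cis to each other) are separated from the bicycle by the spiro carbon. No centre of one half can control the other half, so both halves must be made as single enantiomers.

The O–CH is α to a ketone and carries an acyloxy group, so base can epimerise it, and the cis arrangement in ring A is probably not the more stable one. The β-keto lactone at the quaternary spiro carbon can be cleaved by nucleophiles in a retro-Claisen reaction. The 1,1-disubstituted alkene does not tolerate strong acid.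

The feature that opens the structure is that the spiro carbon is the α-carbon of a β-keto ester whose alkoxy oxygen is the O–CH of the side chain. This pattern arises when a 2-diazocyclohexane-1,3-dione contracts to an acylketene and an alcohol adds to it.

## Retrosynthesis

**18 ⇒ 16.** The bond from the spiro carbon to the CH2 of ring A is cut. Forward, the β-keto ester carbon of 16 displaces the primary chloride through the iodide 17 in a six-membered closure. The neighbouring cut, the ester C–O bond, would require lactonisation onto a carbonyl at a quaternary carbon after an intermolecular alkylation with a β-branched halide. The chosen cut removes ring A and the quaternary stereocentre in one operation. The reaction must give C- rather than O-alkylation, attack on the convex face of the bicycle, and no epimerisation at the O–CH.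

**16 ⇒ 10 + 14 (key step, through 15).** The ester C–O bond and the ring B bond from the future spiro carbon to the ring CH2 are cut together. Esterifying a preformed β-keto acid is ruled out because such acids decarboxylate. A Dieckmann route to ring B needs a separate ester exchange with a hindered alcohol. The Wolff contraction makes the acylating agent and the ring in the same event and needs no coupling reagent. The precursors are of similar size and carry two stereocentres each. The forward reaction must move the CH2, not the quaternary carbon, and the ketene must be captured by the hydroxyl of 14.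

**10 ⇒ 9 ⇒ 8.** The diazo group comes from diazo transfer to the only doubly activated CH2 of dione 8. The racemate 9 is resolved at this stage, because it is neutral, rigid and non-enolisable, whereas the dione itself is acidic and enolised. An enantioselective Michael addition earlier in the sequence was set aside: the β-carbon of 3 is flanked by a tertiary carbinol, and the later alkoxide steps could erode the enantiomeric purity through retro-Michael reaction.

**8 ⇒ 7.** The bond between the ring CH2 flanked by both ketones and the ketone carbon next to C(CH3) is cut (Claisen condensation of a methyl ketone onto an ester). A neighbouring plan would annulate a 3-oxoglutarate onto a preformed α-methylbutenolide. There the doubly stabilised carbanion can attack the lactone carbonyl in a six-membered closure that competes with the wanted one, and the product would be an isomeric dione without the angular methyl group. In 7 the only six-membered closure available is the wanted one.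

**7 ⇒ 6 ⇒ 3 + 4.** The angular methyl group is removed first (C-methylation of a malonate-type lactone). Then the lactone C–O bond and the bond between the two future ring-fusion carbons are cut (Michael addition of malonate 4 to enone 3, then lactonisation through 5). Adding a methylmalonate directly would require a tertiary carbanion to attack a β-carbon next to a quaternary carbinol. Installing the methyl group afterwards with a small electrophile avoids this. The precursors are commodity chemicals.

**3 ⇒ 1 + 2.** The enone is cut at the alkene (cross-metathesis of a tertiary allylic alcohol with a vinyl ketone).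

**14 ⇒ 12 + 13; 12 ⇒ 11.** The bond between the carbinol carbon and the CH that carries the chloromethyl group is cut (carbonyl-ene reaction). The aldehyde carbon of 12 bonds to the less substituted alkene carbon of 13, and a methyl hydrogen is transferred, which creates the isopropenyl group. Both stereocentres, all carbons of ring A and the leaving group for the last step arise in one step. Auxiliary-based aldol routes would need four or more steps. Compound 12 comes from ketone 11 by Riley oxidation of the methyl group.

## Roads not taken

**Alternative 1:** The cut is the bond between the two ring-fusion carbons. Forward, a diazo group between the ketone and the lactone carbonyl of an eight-membered keto lactone is turned into a carbenoid by Rh2(OAc)4 or a chiral carboxylate of divalent rhodium. The carbenoid inserts into a transannular C–H bond and closes rings B and C together to give A1.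

- Merits: two rings and the cis fusion are formed in one step, the quaternary centre that becomes the spiro carbon is already present, and a chiral catalyst could replace a resolution. In that respect it is better than the chosen plan.
- Weak points: the eight-membered keto lactone is itself hard to close. The C–H bond to be attacked is an unactivated CH2 next to a quaternary carbon, and the prenyl alkene of the substrate is an easier target for the carbenoid (cyclopropanation). A1 still lacks the angular methyl group and all of ring A.
- Ring A would have to be raised late from the prenyl group, for instance by an ene reaction with 12 on a crowded substrate, followed by lactonisation.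
- Comparison: the chosen plan accepts a resolution and a late, substrate-controlled spiro centre. In return it makes the ring A carbons and both of their stereocentres on a small molecule, and it needs no medium ring.

**Alternative 2:** The cuts are the bonds from the ring-fusion C(CH3) to the ring-fusion CH and from the future spiro carbon to the ring B CH2. Forward, a 5,5-dialkoxy-1-methylcyclopentadiene and an acrylate ester combine in an endo Diels–Alder reaction under a chiral oxazaborolidinium Lewis acid to give norbornene A2. Its ketal bridge becomes the ring B ketone, and its alkene is later cleaved into both lactone carbonyls.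

- Merits: the enantioselective cycloaddition is a well-founded reaction class and sets the ring-fusion centres absolutely. It is better than the chosen plan on absolute stereocontrol.
- Weak points: dienes of this class dimerise readily. After the cycloaddition the ester must be turned into the tertiary carbinol, the alkene cleaved, and the two carbonyls so released told apart. The one that must be esterified with the hindered alcohol 14 is a β-keto acid once the ketal is removed. The spiro centre is still set by the same late alkylation.
- Comparison: the chosen plan needs fewer changes of oxidation state and forms the hindered ester directly from a ketene. It gives up catalytic absolute control of the bicycle.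

**Alternative 3:** The cuts are the bonds from the spiro carbon to the ketone carbon and to the ring B CH2. Forward, with Sc(OTf)3 (trivalent scandium) a prenyl-substituted α-diazo ester adds to a lactone-fused cyclobutanone. The ring CH2 migrates as nitrogen leaves, and the four-membered ring expands to ring B, giving A3.

- Merits: the quaternary carbon is made in the C–C bond-forming step. Migration of the less substituted carbon is better founded for this ring expansion than for the Wolff shift in an unsymmetrical diazo dione. In this respect it is the safer reaction.
- Weak points: the cyclobutanone next to a quaternary ring-fusion carbon is strained and costly to make. The configuration of the new quaternary centre relative to the bicycle is not assured. A3 carries a prenyl group and a methyl ester in place of ring A, so the two ring A stereocentres would again be set late on a crowded substrate and the methyl ester exchanged for a lactone.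
- Comparison: the chosen plan carries a regiochemical risk in its key step. In return it brings in ring A complete and stereodefined and forms the spiro centre by a simple intramolecular alkylation.

Key step: step 9

## Route

Step 1
Reactants: 1 2-methylbut-3-en-2-ol; 2 but-3-en-2-one
Product: 3 (E)-5-hydroxy-5-methylhex-3-en-2-one
Conditions: second-generation Hoveyda–Grubbs catalyst (2 mol %), 2 (3 equiv), CH2Cl2, 40 °C
Reagents that add atoms: none
Why: Olefin cross-metathesis between a tertiary allylic alcohol, which homodimerises slowly, and an electron-poor vinyl ketone is a matched pairing, and the E-enone is the thermodynamic product.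

Step 2
Reactants: 3 (E)-5-hydroxy-5-methylhex-3-en-2-one; 4 dimethyl propanedioate
Product: 6 racemic methyl (3R*,4S*)-5,5-dimethyl-2-oxo-4-(2-oxopropyl)oxolane-3-carboxylate, via acyclic malonate adduct 5 (not isolated)
Conditions: DBU (0.3 equiv), MeCN, 50 °C; then TsOH·H2O (cat.), toluene, 80 °C
Reagents that add atoms: none
Why: Base-catalysed Michael addition of a malonate to an enone (the first half of the dimedone synthesis) forms the bond between the future ring-fusion carbons; catalytic DBU cannot drive a Claisen step, and the tertiary hydroxyl then closes the γ-lactone on the neighbouring ester, helped by the gem-dimethyl group. The new centre is racemic and the acidic C3–H lets the ester settle trans to the side chain.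

Step 3
Reactants: 6 racemic methyl (3R*,4S*)-5,5-dimethyl-2-oxo-4-(2-oxopropyl)oxolane-3-carboxylate
Product: 7 racemic methyl (3S*,4S*)-3,5,5-trimethyl-2-oxo-4-(2-oxopropyl)oxolane-3-carboxylate
Conditions: MeI, K2CO3, acetone, 40 °C
Reagents that add atoms: iodomethane, CI
Why: C-Alkylation of a malonate-type α-carbomethoxy lactone; methyl iodide should enter trans to the neighbouring 2-oxopropyl group, which puts the ester cis to the ketone chain. The minor epimer would reach the same dione in step 4 through attack on the lactone carbonyl and re-lactonisation.

Step 4
Reactants: 7 racemic methyl (3S*,4S*)-3,5,5-trimethyl-2-oxo-4-(2-oxopropyl)oxolane-3-carboxylate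
Product: 8 racemic (3aS*,7aS*)-3,3,7a-trimethyl-3a,4,6,7a-tetrahydro-2-benzofuran-1,5,7(3H)-trione
Conditions: NaOMe (2.5 equiv), MeOH, reflux; then aq. HCl
Reagents that add atoms: none
Why: Claisen (Dieckmann-type) cyclisation of the methyl ketone enolate onto the ester, the second half of the dimedone synthesis; the six-membered closure is the only one open, and the product is removed from the equilibria as its dione enolate. The cis fusion follows from the cis ester and chain.

Step 5
Reactants: 8 racemic (3aS*,7aS*)-3,3,7a-trimethyl-3a,4,6,7a-tetrahydro-2-benzofuran-1,5,7(3H)-trione
Product: 9 racemic (3aS*,7aS*)-6-diazo-3,3,7a-trimethyl-3a,4,6,7a-tetrahydro-2-benzofuran-1,5,7(3H)-trione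
Conditions: 4-acetamidobenzenesulfonyl azide, Et3N, MeCN, 0 °C to 20 °C
Reagents that add atoms: 4-acetamidobenzenesulfonyl azide, CC(=O)Nc1ccc(cc1)S(=O)(=O)N=[N+]=[N-]
Why: Regitz diazo transfer to the only CH2 flanked by two ketones; the other α-carbon next to the hindered ketone is quaternary.

Step 6
Reactants: 9 racemic (3aS*,7aS*)-6-diazo-3,3,7a-trimethyl-3a,4,6,7a-tetrahydro-2-benzofuran-1,5,7(3H)-trione
Product: 10 (3aS,7aS)-6-diazo-3,3,7a-trimethyl-3a,4,6,7a-tetrahydro-2-benzofuran-1,5,7(3H)-trione
Conditions: preparative SFC, amylose tris(3,5-dimethylphenylcarbamate) phase, CO2/MeOH, 35 °C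
Reagents that add atoms: none
Why: Resolution by chromatography on a chiral stationary phase; the diazo dione is neutral, rigid, non-enolisable and UV-active, and the configuration of the collected enantiomer is to be secured by X-ray analysis with anomalous dispersion before it is carried on.

Step 7
Reactants: 11 3-methylbutan-2-one
Product: 12 3-methyl-2-oxobutanal
Conditions: SeO2 (1.0 equiv), 1,4-dioxane/H2O, reflux; distillation
Reagents that add atoms: selenium dioxide, O=[Se]=O
Why: Riley oxidation of the methyl group of a methyl ketone to the 2-oxoaldehyde; the methine on the other side cannot be taken to a dicarbonyl compound.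

Step 8
Reactants: 12 3-methyl-2-oxobutanal; 13 1-chloro-3-methylbut-2-ene
Product: 14 (4S,5S)-5-(chloromethyl)-4-hydroxy-2,6-dimethylhept-6-en-3-one
Conditions: [Cu((S,S)-t-Bu-box)](SbF6)2 (10 mol %), 13 (3 equiv), CH2Cl2, 0 °C to 20 °C
Reagents that add atoms: none
Why: Catalytic enantioselective carbonyl-ene reaction of a 1,2-dicarbonyl enophile chelated to a bis(oxazoline) complex of divalent copper; the aldehyde carbon bonds to the less substituted alkene carbon and a methyl hydrogen is delivered to oxygen, which creates the isopropenyl group. The ligand shields one face of the chelated aldehyde (4S), and the chloromethyl group should lie on the side of the formyl hydrogen, away from the metal-bound oxygen, which gives the anti (5S) isomer.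

Step 9
Reactants: 10 (3aS,7aS)-6-diazo-3,3,7a-trimethyl-3a,4,6,7a-tetrahydro-2-benzofuran-1,5,7(3H)-trione; 14 (4S,5S)-5-(chloromethyl)-4-hydroxy-2,6-dimethylhept-6-en-3-one
Product: 16 (3S,4S)-3-(chloromethyl)-2,6-dimethyl-5-oxohept-1-en-4-yl (3aS,6aS)-6-hydroxy-3,3,6a-trimethyl-1-oxo-3,3a,4,6a-tetrahydro-1H-cyclopenta[c]furan-5-carboxylate, via acylketene 15 (not isolated)
Conditions: hν (365 nm LED), 10 (1.1 equiv), toluene (degassed, 0.03 M), 20 °C
Reagents that add atoms: none
Why: Excitation of the diazo dione expels N2 and, because the ring holds both carbonyls s-Z to the diazo group, the 1,2-shift is concerted with nitrogen loss: the ring CH2 moves from its carbonyl carbon to the diazo carbon, forming the bond from the future spiro carbon to the ring B CH2 and leaving the exocyclic acylketene 15. The closest known reaction type is the photochemical or thermal Wolff ring contraction of cyclic 2-diazo-1,3-diketones with capture of the acylketene by one equivalent of an alcohol. Ring B is closed by this 1,2-shift, a ring contraction of the six-membered dione and not a cyclisation in Baldwin's sense; the ester C–O bond of the later ring A forms intermolecularly when the hydroxyl of 14 adds across the ketene C=O. No stereocentre is created, since the α-carbon of the β-keto ester is enolised, and the four existing centres are untouched under neutral conditions at 20 °C. The step needs migration of the CH2 and not of the quaternary ring-fusion carbon; the latter carries the lactone carbonyl and is the poorer donor toward the electron-deficient carbon, so the ketone of ring B should stay next to the C(CH3) centre. It also needs the hydroxyl to win over the isobutyryl carbonyl and the alkene of 14, which the high rate of alcohol addition to acylketenes secures, and 365 nm light is absorbed by the diazo chromophore only.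

Step 10
Reactants: 16 (3S,4S)-3-(chloromethyl)-2,6-dimethyl-5-oxohept-1-en-4-yl (3aS,6aS)-6-hydroxy-3,3,6a-trimethyl-1-oxo-3,3a,4,6a-tetrahydro-1H-cyclopenta[c]furan-5-carboxylate
Product: 18 (3aS,5R,5'S,6'S,6aS)-3,3,6a-trimethyl-6'-(2-methylpropanoyl)-5'-(prop-1-en-2-yl)tetrahydrospiro[cyclopenta[c]furan-5(1H),3'-oxane]-1,2',6(6aH)-trione, via primary iodide 17 (not isolated)
Conditions: Cs2CO3 (1.2 equiv), NaI (0.2 equiv), MeCN, 40 °C
Reagents that add atoms: none
Why: Intramolecular C-alkylation of a β-keto ester enolate (6-exo-tet) with Finkelstein assistance; the carbonate deprotonates only the β-keto ester, and the CH2 should approach the face of ring B that carries the ring-fusion H and CH3 (the convex face of the cis-fused bicycle), which sets the spiro centre as 5R.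

## Compound list

1 | 2-methylbut-3-en-2-ol | C=CC(C)(C)O | starting material
2 | but-3-en-2-one | C=CC(C)=O | starting material
3 | (E)-5-hydroxy-5-methylhex-3-en-2-one | CC(=O)/C=C/C(C)(C)O | intermediate
4 | dimethyl propanedioate | COC(=O)CC(=O)OC | starting material
5 | dimethyl 2-[(3S*)-2-hydroxy-2-methyl-5-oxohexan-3-yl]propanedioate (racemic) | CC(=O)C[C@@H](C(C(=O)OC)C(=O)OC)C(C)(C)O | intermediate (not isolated)
6 | methyl (3R*,4S*)-5,5-dimethyl-2-oxo-4-(2-oxopropyl)oxolane-3-carboxylate (racemic, 3,4-trans) | CC(=O)C[C@@H]1C(C)(C)OC(=O)[C@H]1C(=O)OC | intermediate
7 | methyl (3S*,4S*)-3,5,5-trimethyl-2-oxo-4-(2-oxopropyl)oxolane-3-carboxylate (racemic, 3-methyl trans to the 2-oxopropyl group) | CC(=O)C[C@@H]1C(C)(C)OC(=O)[C@]1(C)C(=O)OC | intermediate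
8 | (3aS*,7aS*)-3,3,7a-trimethyl-3a,4,6,7a-tetrahydro-2-benzofuran-1,5,7(3H)-trione (racemic, cis-fused) | O=C1C[C@@H]2C(C)(C)OC(=O)[C@]2(C)C(=O)C1 | intermediate
9 | (3aS*,7aS*)-6-diazo-3,3,7a-trimethyl-3a,4,6,7a-tetrahydro-2-benzofuran-1,5,7(3H)-trione (racemic) | [N-]=[N+]=C1C(=O)C[C@@H]2C(C)(C)OC(=O)[C@]2(C)C1=O | intermediate
10 | (3aS,7aS)-6-diazo-3,3,7a-trimethyl-3a,4,6,7a-tetrahydro-2-benzofuran-1,5,7(3H)-trione | [N-]=[N+]=C1C(=O)C[C@@H]2C(C)(C)OC(=O)[C@]2(C)C1=O | intermediate
11 | 3-methylbutan-2-one | CC(C)C(C)=O | starting material
12 | 3-methyl-2-oxobutanal | CC(C)C(=O)C=O | intermediate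
13 | 1-chloro-3-methylbut-2-ene (prenyl chloride) | CC(C)=CCCl | starting material
14 | (4S,5S)-5-(chloromethyl)-4-hydroxy-2,6-dimethylhept-6-en-3-one | C=C(C)[C@H](CCl)[C@H](O)C(=O)C(C)C | intermediate
15 | (3aS,6aS)-3,3,6a-trimethyl-5-(oxomethylidene)tetrahydro-1H-cyclopenta[c]furan-1,6(6aH)-dione (acylketene) | O=C=C1C[C@@H]2C(C)(C)OC(=O)[C@]2(C)C1=O | intermediate (not isolated)
16 | (3S,4S)-3-(chloromethyl)-2,6-dimethyl-5-oxohept-1-en-4-yl (3aS,6aS)-6-hydroxy-3,3,6a-trimethyl-1-oxo-3,3a,4,6a-tetrahydro-1H-cyclopenta[c]furan-5-carboxylate (β-keto ester, enol form) | ClC[C@@H](C(C)=C)[C@H](OC(=O)C1=C(O)[C@@]2(C)C(=O)OC(C)(C)[C@H]2C1)C(=O)C(C)C | intermediate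
17 | (3S,4S)-3-(iodomethyl)-2,6-dimethyl-5-oxohept-1-en-4-yl (3aS,6aS)-6-hydroxy-3,3,6a-trimethyl-1-oxo-3,3a,4,6a-tetrahydro-1H-cyclopenta[c]furan-5-carboxylate (enol form) | IC[C@@H](C(C)=C)[C@H](OC(=O)C1=C(O)[C@@]2(C)C(=O)OC(C)(C)[C@H]2C1)C(=O)C(C)C | intermediate (not isolated)
18 | (3aS,5R,5'S,6'S,6aS)-3,3,6a-trimethyl-6'-(2-methylpropanoyl)-5'-(prop-1-en-2-yl)tetrahydrospiro[cyclopenta[c]furan-5(1H),3'-oxane]-1,2',6(6aH)-trione (CNP0216954.1) | C=C(C)[C@@H]1C[C@]2(C[C@@H]3C(C)(C)OC(=O)[C@]3(C)C2=O)C(=O)O[C@@H]1C(=O)C(C)C | target

## Step count and risks

Total: 10 steps. Longest linear sequence: 8 steps (steps 1–6, 9, 10). Steps 7 and 8 form the second branch.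

**Step 9 (key step).** The most likely failure is loss of regiocontrol in the 1,2-shift. Both acyl groups are locked syn to the diazo group, and the preference between a primary carbon and a quaternary, α-acyl carbon is argued from electronics, not established. Migration of the ring-fusion carbon would give the isomeric ring with the ketone remote from the C(CH3) centre.

The fallback builds ring B by a Dieckmann closure, whose direction is fixed because the ring-fusion carbon is quaternary, and attaches the side chain by ester exchange. It sets out from 1 and returns at 16.

- Johnson–Claisen rearrangement of 1 with trimethyl orthoacetate (cat. propanoic acid, 140 °C) gives methyl 5-methylhex-4-enoate F1.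
- Oxidative lactone annulation of F1 with the potassium salt of monomethyl 2-methylpropanedioate and Mn(OAc)3 (trivalent manganese) in acetic acid at 70 °C adds the malonyl radical to the CH terminus and closes the lactone on the tertiary cation. This gives methyl (3S*,4S*)-4-(3-methoxy-3-oxopropyl)-3,5,5-trimethyl-2-oxooxolane-3-carboxylate F2 together with its 3-epimer.
- NaOMe in methanol converges both epimers to methyl (3aS,6aS)-6-hydroxy-3,3,6a-trimethyl-1-oxo-3,3a,4,6a-tetrahydro-1H-cyclopenta[c]furan-5-carboxylate F3. It forms as the racemate and is resolved on the chiral phase of step 6.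
- Heating F3 with 14 and catalytic DMAP in toluene at 110 °C over 4 Å molecular sieves exchanges the ester and gives 16.

**Step 8.** The most likely failure is poor or inverted simple diastereoselectivity. Either methyl group can deliver the hydrogen and the chelated enophile can sit in two orientations, so the syn isomer may prevail while the carbinol configuration still follows the ligand.

The fallback sets the carbinol centre by inversion. It sets out from 12 and 13 and returns at 14.

- The ene reaction is run with [Cu((R,R)-t-Bu-box)](SbF6)2, and the syn isomer (4R,5S)-5-(chloromethyl)-4-hydroxy-2,6-dimethylhept-6-en-3-one F4 is separated.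
- Mitsunobu reaction with chloroacetic acid, PPh3 and DIAD in THF at 0 °C inverts C4 and gives (3S,4S)-3-(chloromethyl)-2,6-dimethyl-5-oxohept-1-en-4-yl chloroacetate F5.
- Thiourea and NaHCO3 in ethanol remove the chloroacetyl group under near-neutral conditions to give 14.

**Step 10.** The most likely failure is attack on the concave face. The tether, which carries two stereocentres of its own, may override the preference of the bicycle and give the spiro epimer. O-alkylation through the ester oxygen is the second risk.

The fallback forms the C–C bond with an untethered electrophile, so that only the bicycle decides the face, and closes ring A at the ester C–O bond. It sets out from 10 and 14 and returns at 18.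

- Photolysis of 10 at 365 nm in methanol gives the methyl keto ester F3.
- 14 is silylated (TBSOTf, 2,6-lutidine, CH2Cl2, −78 °C) to (4S,5S)-4-[(tert-butyldimethylsilyl)oxy]-5-(chloromethyl)-2,6-dimethylhept-6-en-3-one F6.
- NaI in refluxing acetone converts F6 into (4S,5S)-4-[(tert-butyldimethylsilyl)oxy]-5-(iodomethyl)-2,6-dimethylhept-6-en-3-one F7.
- Alkylation of F3 with F7 (Cs2CO3, DMF, 50 °C) gives methyl (3aS,5R,6aS)-5-[(2S,3S)-3-[(tert-butyldimethylsilyl)oxy]-5-methyl-4-oxo-2-(prop-1-en-2-yl)hexyl]-3,3,6a-trimethyl-1,6-dioxohexahydro-1H-cyclopenta[c]furan-5-carboxylate F8.
- HF·pyridine in MeCN frees methyl (3aS,5R,6aS)-5-[(2S,3S)-3-hydroxy-5-methyl-4-oxo-2-(prop-1-en-2-yl)hexyl]-3,3,6a-trimethyl-1,6-dioxohexahydro-1H-cyclopenta[c]furan-5-carboxylate F9, which is lactonised with catalytic TsOH in toluene at 80 °C to 18.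

**Step 7.** The most likely failure is loss of site control and over-oxidation. Selenium dioxide can also attack the enol on the methine side, and the product hydrates and oligomerises, which harms the anhydrous ene reaction.

The fallback places the oxygen through a halide. It sets out from 11 and returns at 12.

- Bromination of 11 in methanol at 0–10 °C goes to the methyl group and gives 1-bromo-3-methylbutan-2-one F10.
- Kornblum oxidation of F10 (DMSO, NaHCO3, 20–40 °C) gives 12, which is distilled.

## Further compounds

F1 | step 9 | methyl 5-methylhex-4-enoate | COC(=O)CCC=C(C)C
F2 | step 9 | methyl (3S*,4S*)-4-(3-methoxy-3-oxopropyl)-3,5,5-trimethyl-2-oxooxolane-3-carboxylate (racemic, formed with its 3-epimer) | COC(=O)CC[C@@H]1C(C)(C)OC(=O)[C@]1(C)C(=O)OC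
F3 | step 9 | methyl (3aS,6aS)-6-hydroxy-3,3,6a-trimethyl-1-oxo-3,3a,4,6a-tetrahydro-1H-cyclopenta[c]furan-5-carboxylate (enol form) | COC(=O)C1=C(O)[C@@]2(C)C(=O)OC(C)(C)[C@H]2C1
F4 | step 8 | (4R,5S)-5-(chloromethyl)-4-hydroxy-2,6-dimethylhept-6-en-3-one | C=C(C)[C@H](CCl)[C@@H](O)C(=O)C(C)C
F5 | step 8 | (3S,4S)-3-(chloromethyl)-2,6-dimethyl-5-oxohept-1-en-4-yl chloroacetate | C=C(C)[C@H](CCl)[C@H](OC(=O)CCl)C(=O)C(C)C
F6 | step 10 | (4S,5S)-4-[(tert-butyldimethylsilyl)oxy]-5-(chloromethyl)-2,6-dimethylhept-6-en-3-one | C=C(C)[C@H](CCl)[C@H](O[Si](C)(C)C(C)(C)C)C(=O)C(C)C
F7 | step 10 | (4S,5S)-4-[(tert-butyldimethylsilyl)oxy]-5-(iodomethyl)-2,6-dimethylhept-6-en-3-one | C=C(C)[C@H](CI)[C@H](O[Si](C)(C)C(C)(C)C)C(=O)C(C)C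
F8 | step 10 | methyl (3aS,5R,6aS)-5-[(2S,3S)-3-[(tert-butyldimethylsilyl)oxy]-5-methyl-4-oxo-2-(prop-1-en-2-yl)hexyl]-3,3,6a-trimethyl-1,6-dioxohexahydro-1H-cyclopenta[c]furan-5-carboxylate | C=C(C)[C@H](C[C@]2(C[C@@H]3C(C)(C)OC(=O)[C@]3(C)C2=O)C(=O)OC)[C@H](O[Si](C)(C)C(C)(C)C)C(=O)C(C)C
F9 | step 10 | methyl (3aS,5R,6aS)-5-[(2S,3S)-3-hydroxy-5-methyl-4-oxo-2-(prop-1-en-2-yl)hexyl]-3,3,6a-trimethyl-1,6-dioxohexahydro-1H-cyclopenta[c]furan-5-carboxylate | C=C(C)[C@H](C[C@]2(C[C@@H]3C(C)(C)OC(=O)[C@]3(C)C2=O)C(=O)OC)[C@H](O)C(=O)C(C)C
F10 | step 7 | 1-bromo-3-methylbutan-2-one | CC(C)C(=O)CBr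
A1 | alternative 1 | methyl (3aS,5R,6aS)-3,3-dimethyl-5-(3-methylbut-2-en-1-yl)-1,6-dioxohexahydro-1H-cyclopenta[c]furan-5-carboxylate | CC(C)=CC[C@]1(C[C@@H]2C(C)(C)OC(=O)[C@@H]2C1=O)C(=O)OC
A2 | alternative 2 | methyl 7,7-dimethoxy-1-methylbicyclo[2.2.1]hept-5-ene-2-carboxylate (endo adduct, enantiomer as in the SMILES) | COC(=O)[C@H]1C[C@H]2C=C[C@]1(C)C2(OC)OC
A3 | alternative 3 | methyl (3aS,5R,6aS)-3,3,6a-trimethyl-5-(3-methylbut-2-en-1-yl)-1,6-dioxohexahydro-1H-cyclopenta[c]furan-5-carboxylate | CC(C)=CC[C@]1(C[C@@H]2C(C)(C)OC(=O)[C@]2(C)C1=O)C(=O)OC
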